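**Retrosynthetic overview**

1. Target 15 is a p-quinol methyl ether. Ring numbering used throughout: C1 (C=O), C2 (allyl), C3–H, C4 (quaternary, OMe, side chain), C5 (OMe), C6–H; the side chain is Cα(H)(CH3)–CH2–aryl.
2. Enabling feature: C4 is an oxygen-bearing quaternary carbon para to C1=O and next to the C5–OMe enol ether, so the ring is the 1,2-adduct of 2-allyl-5-methoxy-1,4-benzoquinone 5. In 5 the C1 carbonyl is a vinylogous ester (MeO–C5=C6–C1=O) flanked by the allyl-bearing C2, so a hard carbon nucleophile should attack only C4=O.
3. Key disconnection: the C4–Cα bond and the C4–O–CH3 methyl are made in one three-component operation from quinone 5, the configurationally defined secondary alkyllithium 12 and MeOTf.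
4. Fragments: 5 from 3,4-dimethoxyphenol (O-allylation, Claisen, oxidative demethylation); iodide 11 from 4-bromo-2-methoxyphenol and (S)-propylene oxide (Grignard opening, Appel inversion).
5. No ring is built. Both six-membered rings are bought as arenes; the dienone ring is dearomatised in step 3 and made stereogenic in step 7; desilylation ends the route.

Key step: step 7

**Route**

Step 1
Reactants: 1 3,4-dimethoxyphenol; 2 allyl bromide
Product: 3 4-(allyloxy)-1,2-dimethoxybenzene
Conditions: K2CO3, acetone, reflux
Reagents that add atoms: none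
Why: Williamson ether synthesis of an unhindered phenoxide with a primary allylic bromide should give clean O-alkylation.

Step 2
Reactants: 3 4-(allyloxy)-1,2-dimethoxybenzene
Product: 4 2-allyl-4,5-dimethoxyphenol
Conditions: N,N-diethylaniline, 190 °C
Reagents that add atoms: none
Why: the aromatic Claisen rearrangement ([3,3] shift, then tautomerisation) should deliver the allyl group to the free ortho position that is not flanked by a methoxy group.

Step 3
Reactants: 4 2-allyl-4,5-dimethoxyphenol
Product: 5 2-allyl-5-methoxy-1,4-benzoquinone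
Conditions: PhI(OAc)2, MeCN/H2O, 0 °C
Reagents that add atoms: water, O
Why: hypervalent-iodine oxidative demethylation of a para-methoxyphenol (water adds at the para carbon, methanol is lost) should give the para-quinone and leave the allyl group untouched.

Step 4
Reactants: 6 4-bromo-2-methoxyphenol
Product: 7 (4-bromo-2-methoxyphenoxy)(tert-butyl)dimethylsilane
Conditions: TBSCl, imidazole, DMF, rt
Reagents that add atoms: tert-butyldimethylsilyl chloride, CC(C)(C)[Si](C)(C)Cl
Why: standard silylation of a phenol; the aryl silyl ether should survive Mg, t-BuLi at −100 °C and MeOTf and is removable with fluoride.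

Step 5
Reactants: 7 (4-bromo-2-methoxyphenoxy)(tert-butyl)dimethylsilane; 8 (S)-propylene oxide
Product: 10 (2S)-1-[4-(tert-butyldimethylsilyloxy)-3-methoxyphenyl]propan-2-ol, via arylmagnesium bromide 9 (not isolated)
Conditions: Mg, THF, 50 °C; then CuI (10 mol %), 8, −30 to 0 °C; aq NH4Cl
Reagents that add atoms: none
Why: copper-catalysed Grignard opening of a terminal epoxide should occur at the CH2 terminus, so the stereocentre is taken unchanged from the chiral pool.

Step 6
Reactants: 10 (2S)-1-[4-(tert-butyldimethylsilyloxy)-3-methoxyphenyl]propan-2-ol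
Product: 11 tert-butyl{4-[(2R)-2-iodopropyl]-2-methoxyphenoxy}dimethylsilane
Conditions: PPh3, I2, N-methylimidazole, CH2Cl2, −10 °C
Reagents that add atoms: iodine, II
Why: in the Appel reaction iodide displaces the phosphorus-activated oxygen in an SN2 step, which should give the (R)-iodide by inversion.

Step 7
Reactants: 11 tert-butyl{4-[(2R)-2-iodopropyl]-2-methoxyphenoxy}dimethylsilane; 5 2-allyl-5-methoxy-1,4-benzoquinone
Product: 14 (4S)-4-{(2R)-1-[4-(tert-butyldimethylsilyloxy)-3-methoxyphenyl]propan-2-yl}-4,5-dimethoxy-2-(prop-2-en-1-yl)cyclohexa-2,5-dien-1-one, via secondary alkyllithium 12 (not isolated), via lithium quinol alkoxide 13 (not isolated)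
Conditions: t-BuLi (2.0 equiv), pentane/Et2O 3:2, −100 °C; then 5, THF, −100 to −78 °C; then MeOTf, −78 to 0 °C
Reagents that add atoms: methyl trifluoromethanesulfonate, COS(=O)(=O)C(F)(F)F
Why: Iodine–lithium exchange at −100 °C should convert 11 into the non-stabilised secondary alkyllithium 12 with retention; 12, trapped within seconds by 5, should add to the C4 carbonyl in a four-centre, front-side (retentive) 1,2-addition to give alkoxide 13, which MeOTf O-methylates in the same flask. The closest known reaction types are the 1,2-addition of alkyllithiums to p-benzoquinones (p-quinol synthesis), the stereoretentive generation and carbonyl trapping of secondary alkyllithiums, and the in situ O-alkylation of quinol alkoxides; no ring is closed. The side-chain centre (2R) is fixed by the chiral pool: (S)-propylene oxide, one inversion in step 6 and two retentive events here. The ring centre C4 is set by the face of the carbonyl that is attacked, under 1,2-induction from the incoming carbon only: in the staggered transition state H should take the most crowded sector between the lithium-bound oxygen and the methoxy-bearing C5, CH3 the sector over the flat ring and the arylmethyl group the sector next to C3–H, which gives (4S); the preference is expected to be moderate, and the (4R) epimer, a diastereomer, would be removed by chromatography. The step needs C4 over C1 carbonyl selectivity and 1,2-addition over conjugate addition, electron transfer and deprotonation of the allylic CH2: the vinylogous-ester character and the neighbouring allyl group deactivate and shield C1=O, and a hard lithium reagent at −100 °C in a weakly polar medium favours direct carbonyl addition.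

Step 8
Reactants: 14 (4S)-4-{(2R)-1-[4-(tert-butyldimethylsilyloxy)-3-methoxyphenyl]propan-2-yl}-4,5-dimethoxy-2-(prop-2-en-1-yl)cyclohexa-2,5-dien-1-one
Product: 15 (4S)-4-[(2R)-1-(4-hydroxy-3-methoxyphenyl)propan-2-yl]-4,5-dimethoxy-2-(prop-2-en-1-yl)cyclohexa-2,5-dien-1-one
Conditions: TBAF, AcOH, THF, 0 °C
Reagents that add atoms: none
Why: buffered fluoride cleavage of an aryl silyl ether should free the phenol without touching the quinol ether, the dienone or either stereocentre.

**Compound list**

1 | 3,4-dimethoxyphenol | COc1ccc(O)cc1OC | starting material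
2 | allyl bromide | C=CCBr | starting material
3 | 4-(allyloxy)-1,2-dimethoxybenzene | C=CCOc1ccc(OC)c(OC)c1 | intermediate
4 | 2-allyl-4,5-dimethoxyphenol | C=CCc1cc(OC)c(OC)cc1O | intermediate
5 | 2-allyl-5-methoxy-1,4-benzoquinone | C=CCC1=CC(=O)C(OC)=CC1=O | intermediate
6 | 4-bromo-2-methoxyphenol | COc1cc(Br)ccc1O | starting material
7 | (4-bromo-2-methoxyphenoxy)(tert-butyl)dimethylsilane | COc1cc(Br)ccc1O[Si](C)(C)C(C)(C)C | intermediate
8 | (S)-propylene oxide, (2S)-2-methyloxirane | C[C@H]1CO1 | starting material
9 | [4-(tert-butyldimethylsilyloxy)-3-methoxyphenyl]magnesium bromide (not isolated) | COc1cc([Mg]Br)ccc1O[Si](C)(C)C(C)(C)C | intermediate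
10 | (2S)-1-[4-(tert-butyldimethylsilyloxy)-3-methoxyphenyl]propan-2-ol | C[C@H](O)Cc1ccc(O[Si](C)(C)C(C)(C)C)c(OC)c1 | intermediate
11 | tert-butyl{4-[(2R)-2-iodopropyl]-2-methoxyphenoxy}dimethylsilane | C[C@@H](I)Cc1ccc(O[Si](C)(C)C(C)(C)C)c(OC)c1 | intermediate
12 | {(2R)-1-[4-(tert-butyldimethylsilyloxy)-3-methoxyphenyl]propan-2-yl}lithium (not isolated) | C[C@@H]([Li])Cc1ccc(O[Si](C)(C)C(C)(C)C)c(OC)c1 | intermediate
13 | lithium (1S)-1-{(2R)-1-[4-(tert-butyldimethylsilyloxy)-3-methoxyphenyl]propan-2-yl}-2-methoxy-4-oxo-5-(prop-2-en-1-yl)cyclohexa-2,5-dien-1-olate (not isolated) | C=CCC1=C[C@@]([O-])([C@H](C)Cc2ccc(O[Si](C)(C)C(C)(C)C)c(OC)c2)C(OC)=CC1=O.[Li+] | intermediate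
14 | (4S)-4-{(2R)-1-[4-(tert-butyldimethylsilyloxy)-3-methoxyphenyl]propan-2-yl}-4,5-dimethoxy-2-(prop-2-en-1-yl)cyclohexa-2,5-dien-1-one | C=CCC1=C[C@@](OC)([C@H](C)Cc2ccc(O[Si](C)(C)C(C)(C)C)c(OC)c2)C(OC)=CC1=O | intermediate
15 | (4S)-4-[(2R)-1-(4-hydroxy-3-methoxyphenyl)propan-2-yl]-4,5-dimethoxy-2-(prop-2-en-1-yl)cyclohexa-2,5-dien-1-one | C=CCC1=C[C@@](OC)([C@H](C)Cc2ccc(O)c(OC)c2)C(OC)=CC1=O | target

**Step count and risks**

Total steps: 8. Longest linear sequence: 5 steps (1, 2, 3, 7, 8 or 4, 5, 6, 7, 8).

Steps most likely to fail:

Step 7. The C–C bond formation may lose out to electron transfer from the alkyllithium to the quinone or to epimerisation of 12, and the facial discrimination at the C4 carbonyl may be low, so that much of the material ends as the (4R) epimer. The fallback replaces carbonyl addition by a stereospecific aryl–alkyl coupling followed by oxidative methoxylation. It sets out from alkyllithium 12 (made from 11 as in step 7), which is quenched with 2-isopropoxy-4,4,5,5-tetramethyl-1,3,2-dioxaborolane to give, with retention, 2-{(2R)-1-[4-(tert-butyldimethylsilyloxy)-3-methoxyphenyl]propan-2-yl}-4,4,5,5-tetramethyl-1,3,2-dioxaborolane F1. Commercial 4-bromo-3-methoxyphenol is O-allylated (allyl bromide, K2CO3) to 4-(allyloxy)-1-bromo-2-methoxybenzene F2 and rearranged (Claisen, 190 °C) to 2-allyl-4-bromo-5-methoxyphenol F3. F3 is lithiated at oxygen and at the brominated carbon (n-BuLi, then t-BuLi, THF, −78 °C) and combined with F1 and then Ph3BiF2. The stereoretentive 1,2-migration from boron to the para carbon, followed by rearomatisation, should give 2-allyl-4-{(2R)-1-[4-(tert-butyldimethylsilyloxy)-3-methoxyphenyl]propan-2-yl}-5-methoxyphenol F4. PhI(OAc)2 in MeOH at 0 °C should then add methanol at the para carbon and return to the route at 14, together with the (4R)-epimer of 14 F5. F5 can be reduced back to F4 (Zn, AcOH) and oxidised again, so the unwanted epimer is not lost.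

Step 6. The electron-rich aryl ring may participate (phenonium ion) and iodide may exchange with the product, which would erode the configuration or move the aryl group to the neighbouring carbon. The fallback installs boron instead of iodine and avoids any substitution at the stereocentre. It sets out from 7: bromine–lithium exchange (n-BuLi, −78 °C) and 2-(chloromethyl)-4,4,5,5-tetramethyl-1,3,2-dioxaborolane (Matteson homologation) should give tert-butyl{2-methoxy-4-[(4,4,5,5-tetramethyl-1,3,2-dioxaborolan-2-yl)methyl]phenoxy}dimethylsilane F6. Lithiation–borylation of F6 with ethyl N,N-diisopropylcarbamate and s-BuLi/(−)-sparteine (Et2O, −78 °C, then warming) should give the (R)-boronic ester F1. F1 is carried through the coupling with F3 to phenol F4 and the oxidative methoxylation described above, and the route is rejoined at 14.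

Step 3. The allyl-substituted quinone may be over-oxidised or decompose in the aqueous oxidising medium (attack of water on the product, tautomerisation towards a quinone methide). The fallback separates oxidation and hydrolysis. It sets out from 4: PhI(OAc)2 in dry MeOH at 0 °C should give the quinone monoketal 2-allyl-4,4,5-trimethoxycyclohexa-2,5-dien-1-one F7, which is stable and isolable. Mild hydrolysis (aqueous oxalic acid, THF, rt) should then release the quinone, and the route is rejoined at 5.

**Further compounds**

F1 | step 7 | 2-{(2R)-1-[4-(tert-butyldimethylsilyloxy)-3-methoxyphenyl]propan-2-yl}-4,4,5,5-tetramethyl-1,3,2-dioxaborolane | C[C@@H](B1OC(C)(C)C(C)(C)O1)Cc1ccc(O[Si](C)(C)C(C)(C)C)c(OC)c1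
F2 | step 7 | 4-(allyloxy)-1-bromo-2-methoxybenzene | C=CCOc1ccc(Br)c(OC)c1
F3 | step 7 | 2-allyl-4-bromo-5-methoxyphenol | C=CCc1cc(Br)c(OC)cc1O
F4 | step 7 | 2-allyl-4-{(2R)-1-[4-(tert-butyldimethylsilyloxy)-3-methoxyphenyl]propan-2-yl}-5-methoxyphenol | C=CCc1cc([C@H](C)Cc2ccc(O[Si](C)(C)C(C)(C)C)c(OC)c2)c(OC)cc1O
F5 | step 7 | (4R)-4-{(2R)-1-[4-(tert-butyldimethylsilyloxy)-3-methoxyphenyl]propan-2-yl}-4,5-dimethoxy-2-(prop-2-en-1-yl)cyclohexa-2,5-dien-1-one | C=CCC1=C[C@](OC)([C@H](C)Cc2ccc(O[Si](C)(C)C(C)(C)C)c(OC)c2)C(OC)=CC1=O
F6 | step 6 | tert-butyl{2-methoxy-4-[(4,4,5,5-tetramethyl-1,3,2-dioxaborolan-2-yl)methyl]phenoxy}dimethylsilane | COc1cc(CB2OC(C)(C)C(C)(C)O2)ccc1O[Si](C)(C)C(C)(C)C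
F7 | step 3 | 2-allyl-4,4,5-trimethoxycyclohexa-2,5-dien-1-one | C=CCC1=CC(OC)(OC)C(OC)=CC1=O
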